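**Retrosynthetic overview**
1. The building blocks are 2,5-dimethylhydroquinone (1) and all-E geranylgeraniol (2); the arene ring is bought, not made.
2. Their union, the ring-opened geranylgeranyl hydroquinone (3), is the direct precursor of the target, (R)-β-tocotrienol (4).
3. Disconnection of 4 at O1–C2: enantioselective, proton-initiated 6-endo closure of the ortho phenol of 3 onto its 2',3'-alkene under a confined chiral Brønsted acid. This is the move of tocopherol cyclase; it forms the only new ring (the dihydropyran ring) and sets C2 in the same event, with no protecting groups.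
4. Disconnection of 3 at the aryl–C1' bond: Friedel–Crafts C-allylation of 1 by 2, the chemical counterpart of the prenyl transfer to the hydroquinone.

Assumption: the hand of the chiral acid that gives (R) in step 2 cannot be predicted with certainty; it is to be established by one analytical trial, either hand being available from the corresponding BINOL.

**Step 1**
Reactants: 1 2,5-dimethylbenzene-1,4-diol (2,5-dimethylhydroquinone, 3 equiv, excess recovered); 2 (2E,6E,10E)-3,7,11,15-tetramethylhexadeca-2,6,10,14-tetraen-1-ol (all-E geranylgeraniol, 1 equiv)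
Product: 3 2,5-dimethyl-3-[(2E,6E,10E)-3,7,11,15-tetramethylhexadeca-2,6,10,14-tetraen-1-yl]benzene-1,4-diol
Conditions: BF3·OEt2 (30 mol%), degassed 1,4-dioxane, rt, 16 h, Ar; aqueous NaHCO3 work-up; chromatography (removes bis-allylated material, any 2'Z isomer and any racemic chroman formed by over-reaction)
Reagents that add atoms: none
Why: Friedel–Crafts allylation, in which BF3 ionises the primary allylic alcohol to a configurationally stable transoid allyl cation that the electron-rich hydroquinone captures through its primary terminus at a free ring carbon (the two free positions of 1 are equivalent by symmetry), keeping the 2'E geometry; no stereocentre is formed.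

**Step 2**
Reactants: 3 2,5-dimethyl-3-[(2E,6E,10E)-3,7,11,15-tetramethylhexadeca-2,6,10,14-tetraen-1-yl]benzene-1,4-diol
Product: 4 (R)-β-tocotrienol, (2R)-2,5,8-trimethyl-2-[(3E,7E)-4,8,12-trimethyltrideca-3,7,11-trien-1-yl]-3,4-dihydro-2H-chromen-6-ol
Conditions: IDPi acid HN[P(=NSO2CF3)(O2C20H10Ar2)]2, each O2C20H10Ar2 a 3,3'-diaryl-1,1'-binaphthalene-2,2'-diolate of the same hand with Ar = 3,5-(CF3)2C6H3 (5 mol%, enantiomer chosen for the drawn C2 configuration of 4), degassed toluene (0.05 M), 0 °C → rt, 24–48 h, Ar, dark; Et3N quench, silica
Reagents that add atoms: none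
Why: Proposed new method: the confined chiral acid hydrogen-bonds the ortho phenol, delivers its proton to C2' of the adjacent alkene while the phenol oxygen closes anti on the developing tertiary cation at C3' in a concerted, asynchronous Markovnikov 6-endo event (catalytic asymmetric intramolecular hydroalkoxylation), the pocket telling the methyl group from the C16 chain at C3' and thereby fixing the alkene face and the (R) centre; the three distal trisubstituted alkenes have no internal nucleophile within reach and are not expected to be protonated in a non-polar solvent, and the closest known reaction types are the IDPi-catalysed asymmetric intramolecular hydroalkoxylation of unactivated alkenols and the racemic acid-catalysed chroman closure of prenylated hydroquinones.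

**Compound list**
1 | 2,5-dimethylbenzene-1,4-diol (2,5-dimethylhydroquinone) | Cc1cc(O)c(C)cc1O | starting material
2 | (2E,6E,10E)-3,7,11,15-tetramethylhexadeca-2,6,10,14-tetraen-1-ol (all-E geranylgeraniol) | CC(C)=CCC/C(C)=C/CC/C(C)=C/CC/C(C)=C/CO | starting material
3 | 2,5-dimethyl-3-[(2E,6E,10E)-3,7,11,15-tetramethylhexadeca-2,6,10,14-tetraen-1-yl]benzene-1,4-diol | CC(C)=CCC/C(C)=C/CC/C(C)=C/CC/C(C)=C/Cc1c(C)c(O)cc(C)c1O | intermediate
4 | (R)-β-tocotrienol, (2R)-2,5,8-trimethyl-2-[(3E,7E)-4,8,12-trimethyltrideca-3,7,11-trien-1-yl]-3,4-dihydro-2H-chromen-6-ol | CC(C)=CCC/C(C)=C/CC/C(C)=C/CC[C@]1(C)CCc2c(C)c(O)cc(C)c2O1 | target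

**Totals**
Total step count: 2. Longest linear sequence: 2.

**Steps most likely to fail** (the route has two steps, so both are ranked; there is no third)

First, step 2. The risks are an incomplete ee, protonation of a distal alkene leading to cyclisation within the chain, and racemic background closure. The fallback replaces asymmetric catalysis by resolution and sets out from 3. Compound 3 is closed with p-TsOH·H2O (10 mol%) in toluene at 60 °C to racemic β-tocotrienol F1. The enantiomers of F1 are separated by preparative supercritical-fluid chromatography on an amylose tris(3,5-dimethylphenylcarbamate) phase, and the (R) fraction is 4, where the fallback comes back to the route. The same column serves as a polish if step 2 gives a high but incomplete ee.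

Second, step 1. The risks are a low yield through bis-allylation or O-allylation, partial loss of the 2'E geometry, and premature racemic ring closure. The fallback replaces cationic allylation by directed metalation and allyl–copper coupling and sets out from 1 and 2:
- 1 is methylated (Me2SO4, K2CO3, acetone, reflux) to 1,4-dimethoxy-2,5-dimethylbenzene F2.
- 2 is converted with PBr3 (Et2O, −10 °C) into (2E,6E,10E)-geranylgeranyl bromide F3.
- F2 is lithiated ortho to a methoxy group (n-BuLi, TMEDA, Et2O, 0 °C → rt), transmetalated with CuBr·SMe2 (−40 °C) and alkylated by F3 at its primary carbon to give 1,4-dimethoxy-2,5-dimethyl-3-[(2E,6E,10E)-geranylgeranyl]benzene F4.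
- Oxidative demethylation with (NH4)2Ce(NO3)6 (MeCN/H2O, 0 °C) gives 2,5-dimethyl-3-[(2E,6E,10E)-geranylgeranyl]-1,4-benzoquinone F5.
- Reduction with Na2S2O4 (Et2O/H2O, rt) gives 3, where the fallback comes back to the route.

**Further compounds**
F1 | step 2 | racemic β-tocotrienol, (2RS)-2,5,8-trimethyl-2-[(3E,7E)-4,8,12-trimethyltrideca-3,7,11-trien-1-yl]-3,4-dihydro-2H-chromen-6-ol | CC(C)=CCC/C(C)=C/CC/C(C)=C/CCC1(C)CCc2c(C)c(O)cc(C)c2O1
F2 | step 1 | 1,4-dimethoxy-2,5-dimethylbenzene | COc1cc(C)c(OC)cc1C
F3 | step 1 | (2E,6E,10E)-1-bromo-3,7,11,15-tetramethylhexadeca-2,6,10,14-tetraene (geranylgeranyl bromide) | CC(C)=CCC/C(C)=C/CC/C(C)=C/CC/C(C)=C/CBr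
F4 | step 1 | 1,4-dimethoxy-2,5-dimethyl-3-[(2E,6E,10E)-3,7,11,15-tetramethylhexadeca-2,6,10,14-tetraen-1-yl]benzene | CC(C)=CCC/C(C)=C/CC/C(C)=C/CC/C(C)=C/Cc1c(C)c(OC)cc(C)c1OC
F5 | step 1 | 2,5-dimethyl-3-[(2E,6E,10E)-3,7,11,15-tetramethylhexadeca-2,6,10,14-tetraen-1-yl]cyclohexa-2,5-diene-1,4-dione | CC(C)=CCC/C(C)=C/CC/C(C)=C/CC/C(C)=C/CC1=C(C)C(=O)C=C(C)C1=O
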